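**Plan**
- The ring of the target is the bis-enol tautomer of 3-hexadecylcyclohexane-1,2,4,5-tetrone. Ring carbons C1 and C2 form an oxalyl pair, flanked by the two acidic carbons C3 (carrying the hexadecyl chain) and C6 (CH2), each alpha to a ketone of the C4/C5 pair.
- The retrosynthesis cuts ring bonds C2–C3 and C6–C1, giving diethyl oxalate and icosane-2,3-dione. The diketone is then cut at its own C2–C3 bond into the Weinreb amide of stearic acid and 1-ethoxyvinyllithium.
- Forward, the C20 chain is joined first (amide formation, single acylation of the lithiated vinyl ether, enol ether hydrolysis). The only ring is closed last by twofold acylation with oxalate, directly at the dihydroxyquinone oxidation level.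
- Stereochemistry: the target has no stereocentre and no stereodefined double bond, so nothing has to be set.

Key step: step 4

Remark: the two degenerate hydroxyquinone tautomers interconvert by proton shift, so whichever enol the ring closure delivers first is the compound of the target SMILES.

**Step 1**
Reactants: 1 octadecanoyl chloride (stearoyl chloride)
Product: 2 N-methoxy-N-methyloctadecanamide
Conditions: MeNH(OMe)·HCl (1.1 equiv), Et3N (2.3 equiv), CH2Cl2, 0 °C → rt
Reagents that add atoms: N,O-dimethylhydroxylamine hydrochloride, CNOC.Cl
Why: Nucleophilic acyl substitution of the acid chloride by the liberated hydroxylamine (Schotten–Baumann-type N-acylation, Weinreb amide formation) should be fast and clean, since the chain carries no other functional group.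

**Step 2**
Reactants: 2 N-methoxy-N-methyloctadecanamide; 3 ethyl vinyl ether
Product: 6 2-ethoxyicos-1-en-3-one, via 1-ethoxyvinyllithium 4 (not isolated), via lithium hemiaminal alkoxide 5 (not isolated)
Conditions: 3 (3 equiv), t-BuLi (2.2 equiv), THF, −78 → 0 °C; recool to −78 °C, add 2 in THF, → 0 °C; sat. aq. NH4Cl
Reagents that add atoms: none
Why: Oxygen-directed alpha-lithiation of the enol ether gives acyl-anion equivalent 4, which should add only once to the amide because the five-membered lithium chelate 5 persists until the quench (Weinreb ketone synthesis), after which loss of the hydroxylamine releases the alpha-ethoxy enone.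

**Step 3**
Reactants: 6 2-ethoxyicos-1-en-3-one
Product: 7 icosane-2,3-dione
Conditions: 2 M aq. HCl, THF, rt
Reagents that add atoms: water, O
Why: Acid-catalysed enol ether hydrolysis (C-protonation to an oxocarbenium ion, hydration, loss of ethanol) should turn the masked acetyl group into the free ketone and so deliver the 1,2-diketone without an oxidant.

**Step 4**
Reactants: 7 icosane-2,3-dione; 8 diethyl oxalate
Product: 11 3-hexadecyl-2,5-dihydroxy-1,4-benzoquinone, via potassium enolate of ethyl 2,4,5-trioxodocosanoate 9 (not isolated), via dipotassium 3-hexadecyl-2,5-dioxido-1,4-benzoquinone 10 (not isolated)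
Conditions: KOt-Bu (3.2 equiv), 8 (3 equiv), THF, 0 °C, Ar; 7 in THF added slowly by syringe pump; then rt → 50 °C; then 2 M aq. HCl, 0 °C; recrystallisation from EtOH
Reagents that add atoms: none
Why: Proposed new method: tert-butoxide reversibly enolises the diketone, the less hindered methyl enolate acylates one ester group of the oxalate by addition–elimination to give open-chain enolate 9, and a second deprotonation at the C4 methylene of the former diketone lets that carbon attack the remaining ester carbonyl and expel ethoxide. The closest known reaction types are the Claisen-then-Dieckmann condensation of dialkyl ketones with diethyl oxalate to cyclopentane-1,2,4-triones and the Fichter-type self-condensation of 2-oxoalkanoate esters to 3,6-dialkyl-2,5-dihydroxy-1,4-benzoquinones; an alpha-diketone as the four-carbon bis-enolate partner is the untested element. The six-membered ring closes in a 6-(enolendo)-exo-trig mode, which is favoured for enolates, whereas the competing five-membered aldol onto the neighbouring ketone is disfavoured and that ketone is in any case tied up in the beta-diketonate of 9. No stereocentre is created, and the cyclohexane-1,2,4,5-tetrone tautomerises at once to the dihydroxyquinone, whose twofold deprotonation to 10 makes the sequence irreversible and fixes the oxidation level. The selectivity needed is crossed acylation ahead of aldol self-condensation of the diketone, secured by the non-enolisable oxalate in excess and the slow addition of 7 to base and oxalate; regioselectivity is not an issue because acylation at the methyl or at the methylene first leads to the same ring.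

**Compound list**
1 | octadecanoyl chloride (stearoyl chloride) | CCCCCCCCCCCCCCCCCC(=O)Cl | starting material
2 | N-methoxy-N-methyloctadecanamide | CCCCCCCCCCCCCCCCCC(=O)N(C)OC | intermediate
3 | ethyl vinyl ether (ethoxyethene) | C=COCC | starting material
4 | 1-ethoxyvinyllithium | [Li]C(=C)OCC | intermediate (not isolated)
5 | lithium hemiaminal alkoxide: lithium 2-ethoxy-3-[methoxy(methyl)amino]icos-1-en-3-olate | CCCCCCCCCCCCCCCCCC([O-])(N(C)OC)C(=C)OCC.[Li+] | intermediate (not isolated)
6 | 2-ethoxyicos-1-en-3-one | CCCCCCCCCCCCCCCCCC(=O)C(=C)OCC | intermediate
7 | icosane-2,3-dione | CCCCCCCCCCCCCCCCCC(=O)C(C)=O | intermediate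
8 | diethyl oxalate | CCOC(=O)C(=O)OCC | starting material
9 | potassium enolate of ethyl 2,4,5-trioxodocosanoate | CCCCCCCCCCCCCCCCCC(=O)C(=O)C=C([O-])C(=O)OCC.[K+] | intermediate (not isolated)
10 | dipotassium 3-hexadecyl-2,5-dioxido-1,4-benzoquinone | CCCCCCCCCCCCCCCCC1=C([O-])C(=O)C=C([O-])C1=O.[K+].[K+] | intermediate (not isolated)
11 | 3-hexadecyl-2,5-dihydroxy-1,4-benzoquinone | CCCCCCCCCCCCCCCCC1=C(O)C(=O)C=C(O)C1=O | target

**Totals**
Total step count: 4. Longest linear sequence: 4 steps (1 → 2 → 6 → 7 → 11).

**Steps most likely to fail**

Step 4 (the proposed new method). Aldol self-condensation of the enolised diketone may outrun the crossed acylation, or the sequence may stall after the first acylation. The fallback sets out from 6 and comes back at 11, and uses only known reaction types carried out one at a time.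
- Enone 6 has a single enolisable position, so LiN(SiMe3)2 in THF at −78 °C followed by diethyl oxalate 8 should give, by an ordinary crossed Claisen condensation, ethyl 5-ethoxy-3-hexadecyl-2,4-dioxohex-5-enoate F1.
- Dilute aq. HCl in THF should then hydrolyse the enol ether to ethyl 3-hexadecyl-2,4,5-trioxohexanoate F2.
- NaOEt in EtOH at reflux should close the ring by intramolecular Claisen (Dieckmann-type) acylation of the methyl ketone by the alpha-keto ester, and acidification should give 11.
- In this order the diketone unit is never present during an intermolecular base-mediated step.

Step 2. The strongly basic vinyllithium may deprotonate the amide at its alpha-methylene or trigger N–O cleavage instead of adding, and lithiation of the vinyl ether may be incomplete. The fallback sets out from 2 and comes back at 7, replacing steps 2 and 3 with a sulfur-stabilised acyl anion.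
- 2-Methyl-1,3-dithiane is lithiated with n-BuLi in THF at −30 °C and acylated by 2 to give 1-(2-methyl-1,3-dithian-2-yl)octadecan-1-one F3.
- Oxidative removal of the dithiane with PhI(OCOCF3)2 in MeCN–H2O at rt should give 7.

Step 3. The electron-poor enol ether may hydrolyse sluggishly, and the diketone may undergo acid-promoted aldol self-condensation as it is set free. The fallback sets out from 2 and comes back at 7 and avoids acid altogether.
- CH2=C(CH3)MgBr in THF at 0 °C should convert 2 by Weinreb ketone synthesis into 2-methylicos-1-en-3-one F4.
- Ozonolysis (O3, CH2Cl2, −78 °C; then Me2S) cleaves the methylene carbon and should leave 7 under neutral, cold conditions.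

**Further compounds**
F1 | step 4 | ethyl 5-ethoxy-3-hexadecyl-2,4-dioxohex-5-enoate | CCCCCCCCCCCCCCCCC(C(=O)C(=O)OCC)C(=O)C(=C)OCC
F2 | step 4 | ethyl 3-hexadecyl-2,4,5-trioxohexanoate | CCCCCCCCCCCCCCCCC(C(=O)C(=O)OCC)C(=O)C(C)=O
F3 | step 2 | 1-(2-methyl-1,3-dithian-2-yl)octadecan-1-one | CCCCCCCCCCCCCCCCCC(=O)C1(C)SCCCS1
F4 | step 3 | 2-methylicos-1-en-3-one | CCCCCCCCCCCCCCCCCC(=O)C(C)=C
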